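The rate constants were chosen freely; the result is computed.

At early times c(target) and c(isomer of the product) are still small, so intermediate leaves mainly by its forward exits, and the return steps carry little.

    substrate → intermediate (k1 = 0.12 /s)
    intermediate ⇌ target (K2 = 7.7, k2 = 0.11 /s)
    intermediate ⇌ isomer of the product (K3 = 4.8, k3 = 0.063 /s)
    intermediate → decomposed reagent (k4 = 0.034 /s)
    substrate + target ⇌ idle adduct, settled at all times (K5 = 1700 /M)

| setting | theta | alpha |
|---|---|---|
| substrate | 1.0 mM | 1.0 mM |
| time | 50 s |  |
| remark | everything together in a closed stirred flask, run for 50 s | a single well-mixed tank run continuously and read at steady state, 50 s in it on average |

- a species is counted by the substrate in it: one idle adduct counts as two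
- amounts and yields of target count idle adduct too
- the stated concentrations are those of everything mixed, before any reaction; amounts are the same in each set-up
- in an amount of target, one idle adduct counts as one target
- run time (theta): 50 s

* the set-up with the highest amount of target at the outlet or at the end, in percent of the substrate put in ("none" if the first two lie within 2 percentage points) (theta / alpha / none)
* amount of target at the outlet or at the end, in percent of the substrate put in, theta
* amount of target at the outlet or at the end, in percent of the substrate put in, alpha

The quantity to carry is the branching share, the forward constant towards target divided by the sum of the forward constants of the exits of intermediate: 53.1 %. This is a kinetic-control figure.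

In theta, substrate has a half-life of 5.8 s by the step to intermediate alone. Binding to target stretches this by a factor of 2.70 with the whole charge taken as target, to 15.6 s. Since that is shorter than the 50 s run, the hand figure for theta counts the charge as having passed through intermediate and equals the share.

Each setting changes the exits:

| Setting | Share to target |
|---|---|
| theta as drawn | 53.1 % |
| alpha, outflow as a further exit | 48.5 % |
| theta, step to decomposed reagent struck out | 63.6 % |
| theta, step to isomer struck out | 76.4 % |

In alpha, leaving the adduct aside, a first-order tank converts 85.7 % of substrate, so the hand figure is 41.5 %, below the hand figure for theta. These hand figures ignore the return steps.

The forecast also names theta, but with 45.8 % for theta and 34.5 % for alpha, each lower than the hand figure. Of theta it notes that “The adduct slows substrate use to about 0.07 /s late in the run”.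

The flask gives theta as the better set-up, with 45.6 % in theta against 34.5 % in alpha, a lead of 11 percentage points, wider than the margin. Theta also ends with 26.1 % isomer of the product, so target makes up 63.6 % of the two together. With the step to decomposed reagent struck out, the share goes from 53.1 % to 63.6 %, which scales theta's 45.6 % to 54.6 %; the struck theta flask reads 57.1 %.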